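A computed curve of target that climbs and then sags is easy to trust without knowing which clock is running in the flask, and that is the pitfall I want to avoid here.

    substrate + free catalyst ⇌ catalyst intermediate A (K1 = 9.3 M⁻¹, k1 = 4100 M⁻¹ min⁻¹)
    catalyst intermediate C → free catalyst + target (k2 = 200 min⁻¹)
    reagent + catalyst intermediate A ⇌ catalyst intermediate B (K3 = 1.9 M⁻¹, k3 = 5800 M⁻¹ min⁻¹)
    target + by-product → side product (k4 = 0.74 M⁻¹ min⁻¹)
    2 substrate → self-condensation product (k5 = 0.54 M⁻¹ min⁻¹)
    catalyst intermediate B → by-product + catalyst intermediate C (k6 = 440 min⁻¹)

| setting | violet | green | grey |
|---|---|---|---|
| substrate | 0.13 M | 0.13 M | 0.13 M |
| reagent | 0.260 M | 0.260 M | 0.260 M |
| free catalyst | 0.39 mM | 0.39 mM | 0.39 mM |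
| time | 8.0 min | 25 min | 80 min |

1. which of the two there is more of at the end, violet (target / side product)
2. which of the two there is more of at the end, green (target / side product)
3. which of the two there is more of at the end, grey (target / side product)
4. amount of target at the end, in percent of the substrate charged, violet
5. amount of target at the end, in percent of the substrate charged, green
6. amount of target at the end, in percent of the substrate charged, grey

- in percentages every species weighs as the substrate in it: one self-condensation product counts as two
- two of one species on the left: rate k times its square, two consumed each time
- run time (violet): 8.0 min

I start with the step in which target meets by-product. Each turn of the cycle makes one target and one by-product, and that step removes one of each. The two therefore stay equal, apart from what the catalyst holds, and 0.39 mM is small beside 0.13 M. Two equal partners with no further supply obey a simple rule: the reciprocal of c(target) rises at 0.74 M⁻¹ min⁻¹. If the full charge became target at once, grey would keep 11.5% of it at 80 min.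

My first objection is that self-condensation takes substrate. At the start it uses 0.0183 M min⁻¹. A catalyst needs at least the sum of the two first-order lifetimes for each turn, so the cycle cannot exceed 0.0536 M min⁻¹. Dividing the charge in that proportion leaves a pool of 0.0970 M. This is rough: the cycle runs below its ceiling, which raises the loss, and self-condensation fades with the square of c(substrate), which lowers it.

This gives 13.9 min for the pairing time, the first half-life of the pool against its own partner. Each later half-life is twice the one before, since this is a second-order loss.

My second objection is that the pool does not appear at time zero. At the ceiling it takes 1.81 min to form, which is shorter than the pairing time, so I start the clock there. The real cycle is slower, so this start is too early and my figures should come out low.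

Dividing the pool by one plus the elapsed time over the pairing time gives 51.7% for violet, 28.0% for green and 11.3% for grey. In this reckoning side product draws level with target one pairing time after the clock starts, at 15.7 min. Violet stops earlier and stays with target, while green and grey stop later and go to side product.

The forecast names target, side product and side product, with 54% (50% to 58%), 32% (29% to 35%) and 12% (10.5% to 13.5%), on the ground that “target peaks near 0.07 M at about 8 min and then decays with 1/[target] rising 0.74 per M per min”; my green figure lies below its range.

The simulation gives 53.9% of target in violet, 31.9% in green and 11.9% in grey; the larger of the two products is target in violet, side product in green and side product in grey. Target and side product stand level at 19.7 min, which is 4.00 min later than my clock and pairing time put it. My figures for violet, green and grey lie below the computed ones, which is the direction I expected.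

For the grey charge read at 50 min, the pool and the pairing time give 16.7% of target. The computed flask holds 18.1%, beside 58.0% of side product.

The constants used here were set for the occasion; what happens was integrated by code.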